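# Proposed synthesis of (R)-3-[5,7-dihydroxy-2-(4-hydroxyphenyl)-4-oxo-4H-chromen-8-yl]-3-phenylpropanoic acid by aryne insertion into an arylpropiolic acid

## Analysis of the target

The target is a flavone: ring A (benzo) and ring C (4-pyranone) form the chromen-4-one, ring B is a 4-hydroxyphenyl group on C2, and ring A carries hydroxyls at C5 and C7 and a 2-carboxy-1-phenylethyl chain at C8. The only stereocentre is the benzylic methine of that chain, (R), bonded to C8, a phenyl group, the CH2CO2H arm and hydrogen; there is no second centre, so its absolute sense has to be set once and then left alone. Ring A is substituted at every position but C6: C4a bears the carbonyl carbon C4, C8a bears the ring oxygen O1, and the chain on C8 is wedged between the C7 hydroxyl and C8a. The sensitive groups are the carboxylic acid, which can close a six-membered lactone onto the C7 hydroxyl under acid; the 5,7-dihydroxyflavone core, in which hot protic acid opens ring C and recloses it on the C5 oxygen so that a C8 substituent ends at C6 (Wessely–Moser rearrangement); and the three phenols. The stereocentre has no acidic hydrogen but is doubly benzylic, so radical conditions and very strong bases are kept away from it. The difficulty is one of position: a branched, stereodefined carbon has to sit on C8 and not C6 of a phloroglucinol-type ring, and the pyranone has to be fused on the side next to it. The strategy rests on the adjacent pair C4a/C8a, one carbon bearing carbon (C4) and the other oxygen (O1), with the C5 oxygen beside C4a and the C8 chain beside C8a. This is the pattern left when the acyl group and the oxygen of one carboxylic acid add across a C4a–C8a aryne polarised by the C5 alkoxy group.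

## Retrosynthetic reasoning

**14 from 12.** The three phenols are carried as methyl ethers and the acid as a tert-butyl ester, and all four O–alkyl bonds are cut in one Lewis-acid operation at the end. The acid can close onto the C7 oxygen in that medium, so lactone 13 is accepted as a transient and reopened with aqueous base. The tert-butyl ester is chosen because it resists the alkoxide, organolithium, fluoride and phenoxide met earlier and falls together with the ethers.

**12 from 11.** The O1–C2 bond of ring C is cut. The forward reaction is the addition of the C8a hydroxyl to the ynone in the six-membered mode. Cutting here leaves an open-chain ketone whose two attachments to ring A, C4–C4a and O–C8a, are exactly those an aryne insertion delivers.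

**11 from 8 and 9 through 10.** The bonds C4–C4a and O–C8a are cut together; both come from the carboxyl group of acid 9, which also brings C2, C3 and ring B. Aryne 10 is released from silyl triflate 8. This disconnection is preferred to acylation of a phenol because the C5 methoxy group decides which aryne carbon receives oxygen, so the ring C junction is fixed by the position of silicon and triflate in 8. The forward step has to put oxygen on the carbon next to the chain and then move the acyl group to the neighbouring carbon.

**8 from 5.** The C–Si and O–S bonds are cut. Forward, the phenol of 5 is silylated to 6, bromine–lithium exchange triggers an oxygen-to-carbon silyl shift to phenoxide 7, and 7 is triflated. Silicon ends where bromine was, so the placement of the aryne is reduced to the placement of one bromine atom.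

**5 from 4.** The ester C–O bond is cut, leading back to the lactone. Forward, a hindered alkoxide opens the aryl lactone, which frees the phenol and installs the spectator ester in the same move.

**4 from 3.** The C8–Br bond is cut. Bromination is placed on the lactone, not on the open phenol: with the ring oxygen acylated, the two methoxy groups decide, and C8 is para to one and ortho to the other. On the free phenol the position para to the hydroxyl (C6) would compete.

**3 from 1 and 2.** The C4–phenyl bond is cut, and with it the stereocentre. Forward, an enantioselective conjugate arylation of coumarin 1 with boronic acid 2 sets the centre on a rigid cyclic enoate at the very start. The lactone of 3 then serves as a joint protecting group for the phenol and the acid until step 3.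

## Alternatives that were turned down

**Alternative 1: Asymmetric carbonylative lactonisation of a 1,1-diarylethylene.**
- Disconnection: in lactone A1, (R)-5-hydroxy-7-methoxy-4-phenylchroman-2-one, the lactone O–C(=O) bond, the CH2–C(=O) bond and the C–H bond at the stereocentre are cut. This leads back to the achiral alkene A2, 5-methoxy-2-(1-phenylvinyl)benzene-1,3-diol, and a one-carbon carbonyl source.
- Forward key step: a palladium hydride carrying a chiral diphosphine adds across the alkene of A2 with hydrogen going to the diaryl carbon, the primary alkylpalladium inserts the carbonyl carbon, and one of the two phenols, equivalent by symmetry, closes the six-membered lactone.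
- For it: stereocentre, chain carbon and lactone arise in one catalytic step from a symmetric alkene. There is no regiochemical choice between the phenols, and the atom economy is better than that of a boronic acid addition.
- Against it: the catalyst must distinguish the faces of an alkene whose internal carbon carries two aryl groups, in a hydropalladation that is reversible by beta-hydride elimination, so the enantioselectivity has no firm structural basis. A1 also contains nothing of ring C: C-acylation next to a free phenol (two activated positions compete), chain extension and ring closure would still follow.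
- Comparison: up to the lactone this route is as short as step 1 here and cheaper in reagents, and on that point it is at least as strong. The chosen strategy offers instead a stereocentre set on a rigid cyclic enoate, where the two faces differ clearly, and a ring C whose two bonds to ring A are placed by the aryne precursor and not by electrophilic acylation of a phenol.

**Alternative 2: Ring A built by vinylketene benzannulation.**
- Disconnection: ring A of phenol A3, methyl (R)-3-[2-(benzyloxy)-6-ethoxy-4-hydroxyphenyl]-3-phenylpropanoate, is cut into the four-carbon cyclobutenone A4, methyl (R)-3-[2-(benzyloxy)-4-oxocyclobut-1-en-1-yl]-3-phenylpropanoate, which already holds the stereocentre, and the two-carbon alkyne A5, ethoxyacetylene.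
- Forward key step: heating opens A4 to a vinylketene, which undergoes [2+2] cycloaddition with A5. The new cyclobutenone opens to a dienylketene, and 6π electrocyclisation followed by tautomerisation gives A3 (Danheiser benzannulation).
- For it: the positions of all ring A substituents follow from the mechanism without any directing-group argument. The three ring oxygens come out differently protected (free, benzyl, ethyl), so ring C could later be closed on a chosen oxygen, and the conditions are neutral.
- Against it: A4 is not a simple compound, since its stereocentre has to be created beforehand on a strained vinylogous ester. That centre sits on the carbon that becomes a ketene terminus and must survive prolonged heating. After A3 the whole pyranone with ring B is still missing: acylation between two oxygens, chain extension, ring closure and an extra ether cleavage.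
- Comparison: on regiochemical certainty in ring A this route is stronger than step 2 here, which relies on directing effects. It is far weaker in step economy, because it assembles a ring that can be bought. The differentiated oxygens are not needed when, as in the chosen strategy, the ring-closing oxygen is delivered by the acid and all ethers are removed together at the end.

**Alternative 3: Ring C closed at carbon by an intramolecular Wittig reaction.**
- Disconnection: the C2=C3 double bond of A6, (10R)-5-methoxy-2-(4-methoxyphenyl)-10-phenyl-9,10-dihydro-4H,8H-pyrano[2,3-f]chromene-4,8-dione (the 5,4'-dimethyl ether of 13), is cut. This leads back to A7, (R)-7-methoxy-2-oxo-4-phenyl-6-[(triphenyl-λ5-phosphanylidene)acetyl]chroman-5-yl 4-methoxybenzoate, in which an acyl-stabilised ylide on the future C4a faces an aroyl ester on the future C8a oxygen.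
- Forward key step: the ylide carbon attacks the ester carbonyl and phosphine oxide is expelled, forming C2=C3 and closing ring C.
- For it: the closure can give only the six-membered pyranone, no strong acid or base is involved, and the lactone protects the acid and the C7 oxygen together throughout.
- Against it: A7 has to be prepared from a dihydrocoumarin by C-acylation ortho to a free phenol (again a choice between two activated positions), alpha-halogenation, phosphonium salt formation and O-aroylation of a hindered, hydrogen-bonded phenol. That is about five steps after the stereocentre is in place. Ester carbonyls are sluggish Wittig partners, and a stoichiometric phosphine oxide is produced.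
- Comparison: for the ring-closing event itself this route is more certain than step 6 here, where a six-membered and a five-membered mode compete. The chosen strategy offers in its place one convergent step that makes both bonds between ring A and ring C and brings in ring B with them, so fewer steps follow the stereocentre.

Key step: step 5

## Route

Assumption: in step 1 (R)-SEGPHOS is taken to deliver the phenyl group with the same facial sense as on unsubstituted coumarin, which makes C4 (R). The configuration of 3 is to be confirmed before going on, and the (S)-ligand is used with no other change if the sense proves opposite.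

Step 1
Reactants: 1 5,7-dimethoxycoumarin; 2 phenylboronic acid
Product: 3 (R)-5,7-dimethoxy-4-phenylchroman-2-one
Conditions: Rh(acac)(C2H4)2 (3 mol %), (R)-SEGPHOS (3.3 mol %), 2 (5 equiv, in portions), dioxane/H2O 10:1, 60 °C
Reagents that add atoms: none
Why: Rhodium-catalysed asymmetric 1,4-addition of an arylboronic acid to a coumarin (Hayashi–Miyaura reaction): the phenyl group passes from monovalent rhodium to C4 of the enoate held in the pocket of the chiral diphosphine, and water protonates the rhodium enolate. The lactone presents a single, rigid alkene geometry, so the ligand alone decides the face and C4 should become (R).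

Step 2
Reactants: 3 (R)-5,7-dimethoxy-4-phenylchroman-2-one
Product: 4 (R)-8-bromo-5,7-dimethoxy-4-phenylchroman-2-one
Conditions: NBS (1.0 equiv), MeCN, −10 °C → rt, dark
Reagents that add atoms: N-bromosuccinimide, O=C1CCC(=O)N1Br
Why: Electrophilic aromatic bromination: C8 is para to the C5 methoxy group and ortho to the C7 methoxy group, whereas C6 lies between two methoxy groups and is para only to the weakly donating acylated oxygen, so substitution should go to C8. One equivalent in a polar solvent without light should avoid a second bromination and radical attack at the benzylic stereocentre.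

Step 3
Reactants: 4 (R)-8-bromo-5,7-dimethoxy-4-phenylchroman-2-one
Product: 5 tert-butyl (R)-3-(3-bromo-2-hydroxy-4,6-dimethoxyphenyl)-3-phenylpropanoate
Conditions: KOt-Bu (1.2 equiv), THF, 0 °C; AcOH (1.3 equiv), pH 7 buffer
Reagents that add atoms: potassium tert-butoxide, CC(C)(C)[O-].[K+]
Why: Alkoxide ring opening of an aryl lactone (transesterification): tert-butoxide adds to the carbonyl and the much better leaving group, the phenoxide, is expelled, so the equilibrium lies on the side of the open tert-butyl ester. The stereocentre is beta to the carbonyl and is not deprotonated, and the neutral quench keeps the phenol from closing back.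

Step 4
Reactants: 5 tert-butyl (R)-3-(3-bromo-2-hydroxy-4,6-dimethoxyphenyl)-3-phenylpropanoate
Product: 8 tert-butyl (R)-3-[2,4-dimethoxy-6-(trifluoromethanesulfonyloxy)-5-(trimethylsilyl)phenyl]-3-phenylpropanoate, via aryl silyl ether 6 (not isolated), via lithium silylphenoxide 7 (not isolated)
Conditions: HMDS, THF, 65 °C, then evaporate; n-BuLi (1.05 equiv), THF, −100 → −80 °C; Tf2O (1.2 equiv), −100 → −78 °C; cold aq NaHCO3
Reagents that add atoms: hexamethyldisilazane, C[Si](C)(C)N[Si](C)(C)C; trifluoromethanesulfonic anhydride, O=S(=O)(OS(=O)(=O)C(F)(F)F)C(F)(F)F
Why: Retro-Brook route from an ortho-bromophenol to an ortho-silylaryl triflate: bromine–lithium exchange on 6 at −100 °C is faster than attack on or deprotonation of the tert-butyl ester, and the aryllithium takes the silyl group from the neighbouring oxygen in a 1,3 shift to give 7, which is triflated in the same flask. Silicon therefore ends exactly where bromine was, between the triflate and a methoxy group.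

Step 5
Reactants: 8 tert-butyl (R)-3-[2,4-dimethoxy-6-(trifluoromethanesulfonyloxy)-5-(trimethylsilyl)phenyl]-3-phenylpropanoate; 9 3-(4-methoxyphenyl)propiolic acid
Product: 11 tert-butyl (R)-3-{2-hydroxy-4,6-dimethoxy-3-[3-(4-methoxyphenyl)propioloyl]phenyl}-3-phenylpropanoate, via aryne 10 (not isolated)
Conditions: 9 (2 equiv), CsF (5 equiv), THF, 125 °C, sealed tube
Reagents that add atoms: none
Why: Fluoride attacks silicon in 8 and triflate leaves, releasing aryne 10, whose strained bond joins the future C4a and C8a. The caesium carboxylate of 9 adds through oxygen to C8a, because the C5 methoxy group, an inductive acceptor beside C4a, distorts the aryne so that C8a is the flatter, more electrophilic terminus and the developing negative charge sits on C4a next to oxygen. The C4a aryl anion then attacks the neighbouring ester carbonyl through a four-membered transition state and the adduct opens to the C4a ketone and the C8a phenoxide, a net 1,3 shift of the acyl group from oxygen to carbon that forms C4–C4a after O–C8a. The closest known reaction type is the insertion of arynes into the C–O bond of carboxylic acids to give ortho-hydroxyaryl ketones, which is documented for 3-alkoxyarynes and for arylpropiolic acids. No ring is closed and no stereocentre is made; the existing centre is not part of the reacting system and carries no acidic hydrogen. The selectivity required is regiochemical: oxygen has to bond to C8a although the branched C8 substituent stands next to it, and what secures this is the electronic bias of the C5 methoxy group together with the small size of a carboxylate oxygen, the C7 methoxy group being too remote to override it. Excess fluoride and a hot, weakly polar solvent keep proton donors scarce, so the acyl shift should outrun protonation of the aryl anion, which would stop at the O-aryl ester. Any 11 that already closes to 12 under these conditions is carried into step 6.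

Step 6
Reactants: 11 tert-butyl (R)-3-{2-hydroxy-4,6-dimethoxy-3-[3-(4-methoxyphenyl)propioloyl]phenyl}-3-phenylpropanoate
Product: 12 tert-butyl (R)-3-[5,7-dimethoxy-2-(4-methoxyphenyl)-4-oxo-4H-chromen-8-yl]-3-phenylpropanoate
Conditions: K2CO3 (2 equiv), acetone, 56 °C
Reagents that add atoms: none
Why: Intramolecular oxa-Michael addition of the C8a phenoxide to the ynone, a 6-endo-dig closure that forms O1–C2; in an aprotic medium the phenoxide should attack the electrophilic beta carbon and not the alpha carbon, which would give the five-membered aurone. The only free hydroxyl is on C8a, so only the 8-substituted flavone can result.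

Step 7
Reactants: 12 tert-butyl (R)-3-[5,7-dimethoxy-2-(4-methoxyphenyl)-4-oxo-4H-chromen-8-yl]-3-phenylpropanoate
Product: 14 (R)-3-[5,7-dihydroxy-2-(4-hydroxyphenyl)-4-oxo-4H-chromen-8-yl]-3-phenylpropanoic acid, via O7 lactone 13 (not isolated)
Conditions: BBr3 (10 equiv), CH2Cl2, −78 °C → rt; H2O, 0 °C; LiOH, THF/H2O, rt, argon; 1 M HCl to pH 3, 0 °C
Reagents that add atoms: lithium hydroxide, [Li+].[OH-]
Why: Lewis-acid cleavage of the three aryl methyl ethers and the tert-butyl ester by BBr3; in this medium the freed acid is expected to close, in part or wholly, onto the neighbouring C7 hydroxyl to give 13, which mild aqueous hydroxide reopens before a cold, careful acidification. BBr3 at or below room temperature is chosen over hot protic acid so that ring C is not opened and reclosed on the C5 oxygen (Wessely–Moser rearrangement).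

## Compound list

1 | 5,7-dimethoxycoumarin (5,7-dimethoxy-2H-chromen-2-one) | COc1cc(OC)c2ccc(=O)oc2c1 | starting material
2 | phenylboronic acid | OB(O)c1ccccc1 | starting material
3 | (R)-5,7-dimethoxy-4-phenylchroman-2-one | O=C1C[C@H](c2ccccc2)c2c(OC)cc(OC)cc2O1 | intermediate
4 | (R)-8-bromo-5,7-dimethoxy-4-phenylchroman-2-one | O=C1C[C@H](c2ccccc2)c2c(OC)cc(OC)c(Br)c2O1 | intermediate
5 | tert-butyl (R)-3-(3-bromo-2-hydroxy-4,6-dimethoxyphenyl)-3-phenylpropanoate | CC(C)(C)OC(=O)C[C@H](c1ccccc1)c1c(OC)cc(OC)c(Br)c1O | intermediate
6 | tert-butyl (R)-3-[3-bromo-4,6-dimethoxy-2-(trimethylsilyloxy)phenyl]-3-phenylpropanoate (formed and consumed in step 4) | CC(C)(C)OC(=O)C[C@H](c1ccccc1)c1c(OC)cc(OC)c(Br)c1O[Si](C)(C)C | intermediate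
7 | lithium 2-[(1R)-3-tert-butoxy-3-oxo-1-phenylpropyl]-3,5-dimethoxy-6-(trimethylsilyl)phenolate (formed and consumed in step 4) | CC(C)(C)OC(=O)C[C@H](c1ccccc1)c1c(OC)cc(OC)c([Si](C)(C)C)c1[O-].[Li+] | intermediate
8 | tert-butyl (R)-3-[2,4-dimethoxy-6-(trifluoromethanesulfonyloxy)-5-(trimethylsilyl)phenyl]-3-phenylpropanoate | CC(C)(C)OC(=O)C[C@H](c1ccccc1)c1c(OC)cc(OC)c([Si](C)(C)C)c1OS(=O)(=O)C(F)(F)F | intermediate
9 | 3-(4-methoxyphenyl)propiolic acid | COc1ccc(cc1)C#CC(=O)O | starting material
10 | aryne, tert-butyl (R)-3-(4,6-dimethoxy-2,3-didehydrophenyl)-3-phenylpropanoate (formed and consumed in step 5) | CC(C)(C)OC(=O)C[C@H](c1ccccc1)C1=C(OC)C=C(OC)C#C1 | intermediate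
11 | tert-butyl (R)-3-{2-hydroxy-4,6-dimethoxy-3-[3-(4-methoxyphenyl)propioloyl]phenyl}-3-phenylpropanoate | CC(C)(C)OC(=O)C[C@H](c1ccccc1)c1c(OC)cc(OC)c(C(=O)C#Cc2ccc(OC)cc2)c1O | intermediate
12 | tert-butyl (R)-3-[5,7-dimethoxy-2-(4-methoxyphenyl)-4-oxo-4H-chromen-8-yl]-3-phenylpropanoate | CC(C)(C)OC(=O)C[C@H](c1ccccc1)c1c(OC)cc(OC)c2c(=O)cc(-c3ccc(OC)cc3)oc12 | intermediate
13 | O7 lactone of 14, (10R)-5-hydroxy-2-(4-hydroxyphenyl)-10-phenyl-9,10-dihydro-4H,8H-pyrano[2,3-f]chromene-4,8-dione (formed and consumed in step 7) | O=C1C[C@H](c2ccccc2)c2c(O1)cc(O)c1c(=O)cc(-c3ccc(O)cc3)oc21 | intermediate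
14 | (R)-3-[5,7-dihydroxy-2-(4-hydroxyphenyl)-4-oxo-4H-chromen-8-yl]-3-phenylpropanoic acid | O=C(O)C[C@H](c1ccccc1)c1c(O)cc(O)c2c(=O)cc(-c3ccc(O)cc3)oc12 | target

## Step count and least certain steps

Total step count: 7. Longest linear sequence: 7 steps (1 to 14); acid 9 is used as purchased.

**Step 5 (key step).** Three processes threaten it.
- Addition at the wrong aryne terminus: the branched chain on C8 hinders in-plane approach to C8a, which works against the electronic preference set by the C5 methoxy group.
- Premature protonation of the aryl anion, so that the sequence stops after O-arylation without acyl transfer.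
- Interception of the aryne by the carbonyl oxygen of its own side-chain ester through a six-membered approach, with loss of the tert-butyl group.

Fallback (classical flavone construction): it sets out from 3. Friedel–Crafts acetylation (AcCl, SnCl4, CH2Cl2, −20 °C) should go to C8 for the same electronic reason as in step 2 and give (R)-8-acetyl-5,7-dimethoxy-4-phenylchroman-2-one F1. Opening with KOt-Bu as in step 3 gives tert-butyl (R)-3-(3-acetyl-2-hydroxy-4,6-dimethoxyphenyl)-3-phenylpropanoate F2. Claisen–Schmidt condensation with 4-methoxybenzaldehyde (KOH, EtOH, rt) gives the 2'-hydroxychalcone F3. Oxidative cyclisation (I2 cat., DMSO, 120 °C) closes ring C, and the route is rejoined at 12.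

**Step 2.** Site selection between C8 and C6 may be incomplete, and a second bromination is possible because the ring stays electron-rich after the first. Fallback (directed ortho-metalation in place of electrophilic substitution): it sets out from 3.
- Opening with KOt-Bu and trapping the phenoxide with diethylcarbamoyl chloride gives tert-butyl (R)-3-[2-(diethylcarbamoyloxy)-4,6-dimethoxyphenyl]-3-phenylpropanoate F4.
- LDA (2.5 equiv, THF, −78 °C) first turns the ester into its lithium enolate, which shields it, and then lithiates the ring position between the carbamate and a methoxy group.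
- Me3SiCl gives the C,O-bis-silylated ketene acetal F5, which aqueous work-up hydrolyses to tert-butyl (R)-3-[2-(diethylcarbamoyloxy)-4,6-dimethoxy-3-(trimethylsilyl)phenyl]-3-phenylpropanoate F6.
- Reductive cleavage of the carbamate with Cp2Zr(H)Cl gives tert-butyl (R)-3-[2-hydroxy-4,6-dimethoxy-3-(trimethylsilyl)phenyl]-3-phenylpropanoate F7.
- LiHMDS converts F7 into 7, which is triflated as in step 4, so the route is rejoined at 8.

**Step 4.** n-BuLi may attack or deprotonate the ester in competition with halogen–metal exchange, the aryllithium may be quenched before the silyl shift, and triflation of a phenoxide flanked on both sides may be slow. Fallback (no organolithium in the presence of the ester): it sets out from 4. Palladium-catalysed silylation of the aryl bromide with Me3SiSiMe3 (Pd2(dba)3, 2-(di-tert-butylphosphino)biphenyl, KF, DMPU, 100 °C) gives (R)-5,7-dimethoxy-4-phenyl-8-(trimethylsilyl)chroman-2-one F8. LiOt-Bu in THF opens the lactone to give 7 directly, and triflation as in step 4 rejoins the route at 8.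

**Step 1.** Carbometalation at C4 may be slow because the C5 methoxy group crowds that carbon and the two donor groups lower the electrophilicity of the enoate; protodeboronation of 2 would then win. Fallback (the stereocentre is set by hydride delivery instead of aryl delivery): it sets out from 1 and 2.
- Oxidative Heck arylation (Pd(OAc)2, 1,10-phenanthroline, O2, DMF, 80 °C) gives 5,7-dimethoxy-4-phenylcoumarin F9.
- Asymmetric conjugate reduction with CuH, generated from Cu(OAc)2·H2O and (EtO)2MeSiH with the enantiomer of DTBM-SEGPHOS that leads to the (R) centre (t-BuOH, toluene), is expected to run on to the lactol (4R)-5,7-dimethoxy-4-phenylchroman-2-ol F10.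
- Oxidation of F10 (PhI(OAc)2, TEMPO cat., CH2Cl2) rejoins the route at 3.

**Step 6.** The phenoxide may close in the 5-exo mode at the alpha carbon, and the closure may be slow because the phenoxide is hydrogen-bonded to the ketone and flanked by the chain. Fallback (addition–elimination in place of direct closure on the alkyne): it sets out from 11. Diethylamine in EtOH at rt adds to the ynone to give the enaminone F11. On warming, the phenol displaces the amine at the beta carbon, which can only give the six-membered ring, and the route is rejoined at 12.

**Step 7.** Cleavage of the C7 and 4' methyl ethers may be incomplete at a temperature low enough to avoid acid-induced migration of the C8 substituent to C6, and lactone closure competes throughout. Fallback (nucleophilic demethylation under basic conditions): it sets out from 12. CF3CO2H in CH2Cl2 removes the tert-butyl group and gives (R)-3-[5,7-dimethoxy-2-(4-methoxyphenyl)-4-oxo-4H-chromen-8-yl]-3-phenylpropanoic acid F12, which has no free neighbouring hydroxyl and cannot lactonise. Sodium ethanethiolate (DMF, 120 °C) then removes the three methyl groups by substitution at methyl while the acid is held as its carboxylate, and cold acidification rejoins the route at 14.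

## Further compounds

F1 | step 5 | (R)-8-acetyl-5,7-dimethoxy-4-phenylchroman-2-one | O=C1C[C@H](c2ccccc2)c2c(OC)cc(OC)c(C(C)=O)c2O1
F2 | step 5 | tert-butyl (R)-3-(3-acetyl-2-hydroxy-4,6-dimethoxyphenyl)-3-phenylpropanoate | CC(C)(C)OC(=O)C[C@H](c1ccccc1)c1c(OC)cc(OC)c(C(C)=O)c1O
F3 | step 5 | tert-butyl (R)-3-{2-hydroxy-4,6-dimethoxy-3-[(E)-3-(4-methoxyphenyl)acryloyl]phenyl}-3-phenylpropanoate | CC(C)(C)OC(=O)C[C@H](c1ccccc1)c1c(OC)cc(OC)c(C(=O)/C=C/c2ccc(OC)cc2)c1O
F4 | step 2 | tert-butyl (R)-3-[2-(diethylcarbamoyloxy)-4,6-dimethoxyphenyl]-3-phenylpropanoate | CC(C)(C)OC(=O)C[C@H](c1ccccc1)c1c(OC)cc(OC)cc1OC(=O)N(CC)CC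
F5 | step 2 | (R)-2-[3-tert-butoxy-1-phenyl-3-(trimethylsilyloxy)prop-2-en-1-yl]-3,5-dimethoxy-6-(trimethylsilyl)phenyl diethylcarbamate (double-bond geometry not defined) | CC(C)(C)OC(O[Si](C)(C)C)=C[C@H](c1ccccc1)c1c(OC)cc(OC)c([Si](C)(C)C)c1OC(=O)N(CC)CC
F6 | step 2 | tert-butyl (R)-3-[2-(diethylcarbamoyloxy)-4,6-dimethoxy-3-(trimethylsilyl)phenyl]-3-phenylpropanoate | CC(C)(C)OC(=O)C[C@H](c1ccccc1)c1c(OC)cc(OC)c([Si](C)(C)C)c1OC(=O)N(CC)CC
F7 | step 2 | tert-butyl (R)-3-[2-hydroxy-4,6-dimethoxy-3-(trimethylsilyl)phenyl]-3-phenylpropanoate | CC(C)(C)OC(=O)C[C@H](c1ccccc1)c1c(OC)cc(OC)c([Si](C)(C)C)c1O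
F8 | step 4 | (R)-5,7-dimethoxy-4-phenyl-8-(trimethylsilyl)chroman-2-one | O=C1C[C@H](c2ccccc2)c2c(OC)cc(OC)c([Si](C)(C)C)c2O1
F9 | step 1 | 5,7-dimethoxy-4-phenylcoumarin | COc1cc(OC)c2c(-c3ccccc3)cc(=O)oc2c1
F10 | step 1 | (4R)-5,7-dimethoxy-4-phenylchroman-2-ol (mixture of anomers) | OC1C[C@H](c2ccccc2)c2c(OC)cc(OC)cc2O1
F11 | step 6 | tert-butyl (R)-3-{3-[3-(diethylamino)-3-(4-methoxyphenyl)acryloyl]-2-hydroxy-4,6-dimethoxyphenyl}-3-phenylpropanoate (double-bond geometry not defined) | CC(C)(C)OC(=O)C[C@H](c1ccccc1)c1c(OC)cc(OC)c(C(=O)C=C(N(CC)CC)c2ccc(OC)cc2)c1O
F12 | step 7 | (R)-3-[5,7-dimethoxy-2-(4-methoxyphenyl)-4-oxo-4H-chromen-8-yl]-3-phenylpropanoic acid | O=C(O)C[C@H](c1ccccc1)c1c(OC)cc(OC)c2c(=O)cc(-c3ccc(OC)cc3)oc12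
A1 | alternative 1 | (R)-5-hydroxy-7-methoxy-4-phenylchroman-2-one | O=C1C[C@H](c2ccccc2)c2c(O)cc(OC)cc2O1
A2 | alternative 1 | 5-methoxy-2-(1-phenylvinyl)benzene-1,3-diol | C=C(c1ccccc1)c1c(O)cc(OC)cc1O
A3 | alternative 2 | methyl (R)-3-[2-(benzyloxy)-6-ethoxy-4-hydroxyphenyl]-3-phenylpropanoate | COC(=O)C[C@H](c1ccccc1)c1c(OCC)cc(O)cc1OCc1ccccc1
A4 | alternative 2 | methyl (R)-3-[2-(benzyloxy)-4-oxocyclobut-1-en-1-yl]-3-phenylpropanoate | COC(=O)C[C@H](c1ccccc1)C1=C(OCc2ccccc2)CC1=O
A5 | alternative 2 | ethoxyacetylene | C#COCC
A6 | alternative 3 | (10R)-5-methoxy-2-(4-methoxyphenyl)-10-phenyl-9,10-dihydro-4H,8H-pyrano[2,3-f]chromene-4,8-dione | O=C1C[C@H](c2ccccc2)c2c(O1)cc(OC)c1c(=O)cc(-c3ccc(OC)cc3)oc21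
A7 | alternative 3 | (R)-7-methoxy-2-oxo-4-phenyl-6-[(triphenyl-λ5-phosphanylidene)acetyl]chroman-5-yl 4-methoxybenzoate | O=C1C[C@H](c2ccccc2)c2c(O1)cc(OC)c(C(=O)C=P(c1ccccc1)(c1ccccc1)c1ccccc1)c2OC(=O)c1ccc(OC)cc1
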